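**Retrosynthetic overview**
1. Structural basis: ring B carries oxygens at C2 and C4, the prenyl group at C3 between them and the diketone carbon at C1. This is the pattern of a 2-prenylcyclohexane-1,3-dione acylated at its α′ carbon, so ring B is carried as a cyclohexenone and aromatised late.
2. Licoagrodione 22 ⇐ bis-MOM benzil 21 ⇐ ketol 20 ⇐ silyl ether 19 ⇐ (selenoxide elimination, tautomerisation) 6-acylcyclohexenone 14.
3. Key disconnection: the ring B C1–C(=O) bond of 14, made by Claisen acylation of the kinetic C6 lithium enolate 12 of vinylogous ester 4 with the O-silyl mandelate 11.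
4. 4 comes from cyclohexane-1,3-dione 1 and prenyl bromide 2, then MOMCl; 11 comes from 2-bromo-5-methoxyphenol 5 via MOM ether 6, Br/Li exchange, diethyl oxalate 7, NaBH4 and TBSCl.
5. Ring order: ring A is aromatic from the start; ring B enters as the saturated dione and becomes aromatic in step 9; no ring is closed by cyclisation.

Key step: step 7

Remark on the chemistry: the target has no stereocentre. The carbinol carbon (compounds 10 to 20) is carried racemic and C6 of the acylated enone (14, 16, 17) as a mixture, because both end as sp2 carbons.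

**Route**

Step 1
Reactants: 1 cyclohexane-1,3-dione; 2 prenyl bromide (1-bromo-3-methylbut-2-ene)
Product: 3 2-(3-methylbut-2-enyl)cyclohexane-1,3-dione
Conditions: KOH (1.0 equiv), H2O, 0 °C → rt
Reagents that add atoms: none
Why: SN2 C-alkylation of the 1,3-dione enolate at the doubly activated C2, favoured in water because the enolate oxygens are hydrogen-bonded and the soft allylic bromide prefers carbon.

Step 2
Reactants: 3 2-(3-methylbut-2-enyl)cyclohexane-1,3-dione
Product: 4 3-(methoxymethoxy)-2-(3-methylbut-2-enyl)cyclohex-2-en-1-one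
Conditions: MOMCl (1.2 equiv), iPr2NEt (1.5 equiv), CH2Cl2, 0 °C; chromatography on Et3N-deactivated silica
Reagents that add atoms: chloromethyl methyl ether (MOMCl), COCCl
Why: O-alkylation of the enolised 2-substituted dione by the hard chloromethyl ether (vinylogous ester formation) is preferred over C-alkylation at the substituted C2, and the symmetry of 3 allows only one product.

Step 3
Reactants: 5 2-bromo-5-methoxyphenol
Product: 6 1-bromo-4-methoxy-2-(methoxymethoxy)benzene
Conditions: MOMCl (1.3 equiv), iPr2NEt (1.6 equiv), CH2Cl2, 0 °C → rt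
Reagents that add atoms: chloromethyl methyl ether (MOMCl), COCCl
Why: Williamson-type etherification of the phenol gives an acetal that is stable to all basic and organometallic steps that follow.

Step 4
Reactants: 6 1-bromo-4-methoxy-2-(methoxymethoxy)benzene; 7 diethyl oxalate
Product: 9 ethyl 2-[4-methoxy-2-(methoxymethoxy)phenyl]-2-oxoacetate, via aryllithium 8 (not isolated)
Conditions: n-BuLi (1.05 equiv), THF, −78 °C; cannulation into 7 (3 equiv), THF, −78 °C; AcOH quench
Reagents that add atoms: none
Why: Bromine–lithium exchange is faster than any ortho-lithiation and gives 8 regiospecifically, and inverse addition to excess oxalate at −78 °C limits the reaction to mono-acylation (acylation of an organolithium with a dialkyl oxalate).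

Step 5
Reactants: 9 ethyl 2-[4-methoxy-2-(methoxymethoxy)phenyl]-2-oxoacetate
Product: 10 ethyl 2-hydroxy-2-[4-methoxy-2-(methoxymethoxy)phenyl]acetate (racemic)
Conditions: NaBH4 (0.5 equiv), EtOH, −20 → 0 °C
Reagents that add atoms: none
Why: Borohydride reduction of the ketone of an α-keto ester is much faster than reduction of the ester, ethanol matches the ester alkoxide, and the new carbinol centre is formed racemic, which is immaterial because it is reoxidised in step 11.

Step 6
Reactants: 10 ethyl 2-hydroxy-2-[4-methoxy-2-(methoxymethoxy)phenyl]acetate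
Product: 11 ethyl 2-(tert-butyldimethylsilyloxy)-2-[4-methoxy-2-(methoxymethoxy)phenyl]acetate (racemic)
Conditions: TBSCl (1.3 equiv), imidazole (2.5 equiv), DMF, rt
Reagents that add atoms: tert-butyldimethylsilyl chloride (TBSCl), CC(C)(C)[Si](C)(C)Cl
Why: Imidazole-mediated silylation of the secondary benzylic alcohol masks the hydroxyl as a base-stable group for the enolate acylation.

Step 7
Reactants: 4 3-(methoxymethoxy)-2-(3-methylbut-2-enyl)cyclohex-2-en-1-one; 11 ethyl 2-(tert-butyldimethylsilyloxy)-2-[4-methoxy-2-(methoxymethoxy)phenyl]acetate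
Product: 14 6-{2-(tert-butyldimethylsilyloxy)-2-[4-methoxy-2-(methoxymethoxy)phenyl]acetyl}-3-(methoxymethoxy)-2-(3-methylbut-2-enyl)cyclohex-2-en-1-one (mixture of stereoisomers and enol forms), via lithium dienolate 12 (not isolated), via lithium diketonate 13 (not isolated)
Conditions: LiN(iPr)2 (2.2 equiv), 4 (2.2 equiv), THF, −78 °C; then 11 (1.0 equiv), −78 → −20 °C; AcOH quench
Reagents that add atoms: none
Why: LiN(iPr)2 removes the kinetically most accessible C6–H of vinylogous ester 4 at −78 °C to give the cross-conjugated dienolate 12, whose C6 adds to the ester carbonyl of 11; loss of ethoxide forms the C6–C(=O) bond (the future ring B C1–ketone bond), and a second equivalent of 12 deprotonates the acidic β-diketone to diketonate 13, which is why 12 is used in twofold amount and no free amide base is left to attack 11. The closest known reaction type is the crossed Claisen acylation of kinetic α′-enolates of 3-alkoxycyclohex-2-enones with esters. No ring is closed. C6 and the carbinol carbon are formed without control as a mixture, which does not matter because C6 becomes an aromatic carbon in step 9 and the carbinol carbon a ketone in step 11. The step needs α′ (C6) over γ (C4) deprotonation, secured by irreversible kinetic deprotonation with the hindered lithium amide at low temperature, and C-acylation over proton transfer from the α-C–H of 11, which is favoured by inductive activation of the ester carbonyl by the α-silyloxy group and by steric shielding of that C–H by the silyl ether and the ortho-substituted aryl ring.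

Step 8
Reactants: 14 6-acyl-3-(methoxymethoxy)-2-prenylcyclohex-2-en-1-one (β-diketone from step 7)
Product: 16 6-{2-(tert-butyldimethylsilyloxy)-2-[4-methoxy-2-(methoxymethoxy)phenyl]acetyl}-3-(methoxymethoxy)-2-(3-methylbut-2-enyl)-6-(phenylselanyl)cyclohex-2-en-1-one (mixture of diastereomers), via sodium enolate 15 (not isolated)
Conditions: NaH (1.1 equiv), THF, 0 °C; PhSeCl (1.05 equiv), −78 → 0 °C
Reagents that add atoms: phenylselenenyl chloride (PhSeCl), Cl[Se]c1ccccc1
Why: C-selenenylation of a preformed β-diketonate at its central carbon (the standard enolate selenenylation of 2-acylcycloalkanones) is far faster at −78 °C than addition of the selenenyl chloride to the prenyl alkene when no excess electrophile is present; the new quaternary centre is uncontrolled and is removed in step 9.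

Step 9
Reactants: 16 6-acyl-6-(phenylselanyl)cyclohexenone from step 8
Product: 19 2-(tert-butyldimethylsilyloxy)-1-[2-hydroxy-4-(methoxymethoxy)-3-(3-methylbut-2-enyl)phenyl]-2-[4-methoxy-2-(methoxymethoxy)phenyl]ethan-1-one (racemic), via selenoxide 17 (not isolated), via dienone tautomer 18 (not isolated)
Conditions: 30% aq. H2O2 (3 equiv), pyridine (2 equiv), CH2Cl2, 0 °C → rt
Reagents that add atoms: none
Why: Oxidation at selenium and syn-elimination of the selenoxide (selenoxide elimination) can only involve the C5 hydrogens, giving the cross-conjugated dienone 18, which tautomerises to the hydrogen-bonded 2-hydroxyaryl ketone 19 with gain of aromaticity.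

Step 10
Reactants: 19 silyl ether from step 9
Product: 20 2-hydroxy-1-[2-hydroxy-4-(methoxymethoxy)-3-(3-methylbut-2-enyl)phenyl]-2-[4-methoxy-2-(methoxymethoxy)phenyl]ethan-1-one (racemic)
Conditions: TBAF (1.2 equiv), AcOH (1.2 equiv), THF, 0 °C
Reagents that add atoms: none
Why: Fluoride cleavage of the silyl ether, buffered with acetic acid so that the benzoin-type ketol is not enolised or air-oxidised uncontrollably, leaves the aryl methoxymethyl ethers untouched.

Step 11
Reactants: 20 ketol from step 10
Product: 21 1-[2-hydroxy-4-(methoxymethoxy)-3-(3-methylbut-2-enyl)phenyl]-2-[4-methoxy-2-(methoxymethoxy)phenyl]ethane-1,2-dione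
Conditions: Dess–Martin periodinane (1.3 equiv), CH2Cl2, 0 °C → rt
Reagents that add atoms: none
Why: Dess–Martin oxidation of the secondary benzylic α-ketol to the 1,2-diketone runs under near-neutral conditions that should spare the chelated phenol, the acetals and the alkene.

Step 12
Reactants: 21 bis-MOM benzil from step 11
Product: 22 licoagrodione, 1-[2,4-dihydroxy-3-(3-methylbut-2-enyl)phenyl]-2-(2-hydroxy-4-methoxyphenyl)ethane-1,2-dione
Conditions: 3 M aq. HCl, THF, 40 °C, stopped as soon as 21 is consumed
Reagents that add atoms: none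
Why: Acid-catalysed hydrolysis of the two aryl methoxymethyl acetals is faster than protonation of the trisubstituted alkene in dilute aqueous acid, and the non-alcoholic cosolvent avoids ketal formation at the 1,2-dione.

**Compound list**
1 | cyclohexane-1,3-dione | O=C1CCCC(=O)C1 | starting material
2 | prenyl bromide (1-bromo-3-methylbut-2-ene) | CC(C)=CCBr | starting material
3 | 2-(3-methylbut-2-enyl)cyclohexane-1,3-dione | O=C1CCCC(=O)C1CC=C(C)C | intermediate
4 | 3-(methoxymethoxy)-2-(3-methylbut-2-enyl)cyclohex-2-en-1-one | COCOC1=C(CC=C(C)C)C(=O)CCC1 | intermediate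
5 | 2-bromo-5-methoxyphenol | COc1ccc(Br)c(O)c1 | starting material
6 | 1-bromo-4-methoxy-2-(methoxymethoxy)benzene | COCOc1cc(OC)ccc1Br | intermediate
7 | diethyl oxalate | CCOC(=O)C(=O)OCC | starting material
8 | [4-methoxy-2-(methoxymethoxy)phenyl]lithium (not isolated) | [Li]c1ccc(OC)cc1OCOC | intermediate
9 | ethyl 2-[4-methoxy-2-(methoxymethoxy)phenyl]-2-oxoacetate | CCOC(=O)C(=O)c1ccc(OC)cc1OCOC | intermediate
10 | ethyl 2-hydroxy-2-[4-methoxy-2-(methoxymethoxy)phenyl]acetate (racemic) | CCOC(=O)C(O)c1ccc(OC)cc1OCOC | intermediate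
11 | ethyl 2-(tert-butyldimethylsilyloxy)-2-[4-methoxy-2-(methoxymethoxy)phenyl]acetate (racemic) | CCOC(=O)C(O[Si](C)(C)C(C)(C)C)c1ccc(OC)cc1OCOC | intermediate
12 | lithium 5-(methoxymethoxy)-6-(3-methylbut-2-enyl)cyclohexa-1,5-dien-1-olate, the kinetic C6 enolate of 4 (not isolated) | [Li+].[O-]C1=CCCC(OCOC)=C1CC=C(C)C | intermediate
13 | lithium enolate of β-diketone 14 (not isolated) | [Li+].COCOC1=C(CC=C(C)C)C(=O)C(=C([O-])C(O[Si](C)(C)C(C)(C)C)c2ccc(OC)cc2OCOC)CC1 | intermediate
14 | 6-{2-(tert-butyldimethylsilyloxy)-2-[4-methoxy-2-(methoxymethoxy)phenyl]acetyl}-3-(methoxymethoxy)-2-(3-methylbut-2-enyl)cyclohex-2-en-1-one (mixture of stereoisomers and enol forms) | COCOC1=C(CC=C(C)C)C(=O)C(C(=O)C(O[Si](C)(C)C(C)(C)C)c2ccc(OC)cc2OCOC)CC1 | intermediate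
15 | sodium enolate of β-diketone 14 (not isolated) | [Na+].COCOC1=C(CC=C(C)C)C(=O)C(=C([O-])C(O[Si](C)(C)C(C)(C)C)c2ccc(OC)cc2OCOC)CC1 | intermediate
16 | 6-(phenylselanyl) derivative of 14 (mixture of diastereomers) | COCOC1=C(CC=C(C)C)C(=O)C([Se]c3ccccc3)(C(=O)C(O[Si](C)(C)C(C)(C)C)c2ccc(OC)cc2OCOC)CC1 | intermediate
17 | 6-(phenylseleninyl) derivative of 14, the selenoxide (not isolated) | COCOC1=C(CC=C(C)C)C(=O)C([Se](=O)c3ccccc3)(C(=O)C(O[Si](C)(C)C(C)(C)C)c2ccc(OC)cc2OCOC)CC1 | intermediate
18 | 2-{2-(tert-butyldimethylsilyloxy)-2-[4-methoxy-2-(methoxymethoxy)phenyl]acetyl}-5-(methoxymethoxy)-6-(3-methylbut-2-enyl)cyclohexa-2,5-dien-1-one (not isolated) | COCOC1=C(CC=C(C)C)C(=O)C(C(=O)C(O[Si](C)(C)C(C)(C)C)c2ccc(OC)cc2OCOC)=CC1 | intermediate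
19 | 2-(tert-butyldimethylsilyloxy)-1-[2-hydroxy-4-(methoxymethoxy)-3-(3-methylbut-2-enyl)phenyl]-2-[4-methoxy-2-(methoxymethoxy)phenyl]ethan-1-one (racemic) | COCOc1ccc(C(=O)C(O[Si](C)(C)C(C)(C)C)c2ccc(OC)cc2OCOC)c(O)c1CC=C(C)C | intermediate
20 | 2-hydroxy-1-[2-hydroxy-4-(methoxymethoxy)-3-(3-methylbut-2-enyl)phenyl]-2-[4-methoxy-2-(methoxymethoxy)phenyl]ethan-1-one (racemic) | COCOc1ccc(C(=O)C(O)c2ccc(OC)cc2OCOC)c(O)c1CC=C(C)C | intermediate
21 | 1-[2-hydroxy-4-(methoxymethoxy)-3-(3-methylbut-2-enyl)phenyl]-2-[4-methoxy-2-(methoxymethoxy)phenyl]ethane-1,2-dione | COCOc1ccc(C(=O)C(=O)c2ccc(OC)cc2OCOC)c(O)c1CC=C(C)C | intermediate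
22 | licoagrodione | COc1ccc(C(=O)C(=O)c2ccc(O)c(CC=C(C)C)c2O)c(O)c1 | target

**Step count**
Total steps: 12. Longest linear sequence: 10 (steps 3 to 12); the ring B branch (steps 1 and 2) joins at step 7.

**Steps most likely to fail**

Step 7. The enolate 12 may act as a base toward the α-C–H of ester 11 instead of adding to its hindered carbonyl, and the kinetic enolate may equilibrate to the γ-dienolate on warming, so that conversion stays low. The fallback replaces the Claisen acylation by an aldol addition followed by oxidation, keeping the same bond. It sets out from ester 11: iBu2AlH (CH2Cl2, −78 °C) should give 2-(tert-butyldimethylsilyloxy)-2-[4-methoxy-2-(methoxymethoxy)phenyl]acetaldehyde F1. Addition of F1 to enolate 12 (1.1 equiv, THF, −78 °C, where aldehyde addition is much faster than proton transfer) should give the aldol 6-{2-(tert-butyldimethylsilyloxy)-1-hydroxy-2-[4-methoxy-2-(methoxymethoxy)phenyl]ethyl}-3-(methoxymethoxy)-2-(3-methylbut-2-enyl)cyclohex-2-en-1-one F2. Dess–Martin oxidation of F2 returns to the route at β-diketone 14.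

Step 8. The selenenyl chloride may add across the electron-rich prenyl alkene, and the selenenic acid released in step 9 may add to the same alkene. The fallback avoids selenium altogether by a one-pot sulfur-based dehydrogenation (Mukaiyama dehydrogenation). It sets out from 14, which is deprotonated with LiN(SiMe3)2 (THF, −78 °C) to diketonate 13 and treated with N-tert-butylbenzenesulfinimidoyl chloride. The central carbon should attack sulfur to give the α-sulfilimine F3, whose nitrogen removes a C5 hydrogen in an intramolecular syn-elimination at low temperature. This gives dienone 18, and the fallback returns to the route at phenol 19.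

Step 12. During acetal hydrolysis the protic acid may protonate the prenyl alkene, which then cyclises onto a flanking phenol oxygen to a chroman. The fallback replaces hydrolysis by an acetal-to-silyl-ether exchange under buffered aprotic conditions. It sets out from 21: Me3SiOTf and 2,2′-bipyridyl (CH3CN, 0 °C → rt) should convert both aryl methoxymethyl ethers, and the free C2 hydroxyl, into trimethylsilyl ethers, giving 1-[3-(3-methylbut-2-enyl)-2,4-bis(trimethylsilyloxy)phenyl]-2-[4-methoxy-2-(trimethylsilyloxy)phenyl]ethane-1,2-dione F4. Hydrolysis of the aryl silyl ethers with water at neutral pH returns to the route at 22.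

**Further compounds**
F1 | step 7 | 2-(tert-butyldimethylsilyloxy)-2-[4-methoxy-2-(methoxymethoxy)phenyl]acetaldehyde (racemic) | O=CC(O[Si](C)(C)C(C)(C)C)c1ccc(OC)cc1OCOC
F2 | step 7 | 6-{2-(tert-butyldimethylsilyloxy)-1-hydroxy-2-[4-methoxy-2-(methoxymethoxy)phenyl]ethyl}-3-(methoxymethoxy)-2-(3-methylbut-2-enyl)cyclohex-2-en-1-one (mixture of diastereomers) | COCOC1=C(CC=C(C)C)C(=O)C(C(O)C(O[Si](C)(C)C(C)(C)C)c2ccc(OC)cc2OCOC)CC1
F3 | step 8 | 6-(N-tert-butyl-S-phenylsulfinimidoyl) derivative of 14 (not isolated) | COCOC1=C(CC=C(C)C)C(=O)C(S(=NC(C)(C)C)c3ccccc3)(C(=O)C(O[Si](C)(C)C(C)(C)C)c2ccc(OC)cc2OCOC)CC1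
F4 | step 12 | 1-[3-(3-methylbut-2-enyl)-2,4-bis(trimethylsilyloxy)phenyl]-2-[4-methoxy-2-(trimethylsilyloxy)phenyl]ethane-1,2-dione | COc1ccc(C(=O)C(=O)c2ccc(O[Si](C)(C)C)c(CC=C(C)C)c2O[Si](C)(C)C)c(O[Si](C)(C)C)c1
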